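**Plan**

- Cuts, in retrosynthetic order: the CH2 bridge between ring A and ring C (back to formaldehyde); the three aryl O–H (as methyl ethers); in ring B the bond between the acetyl-bearing carbon and the ring carbonyl next to the CMe2 carbon; the aryl–butyryl bond; the pyranone ring (to acetylketene and an enol silane); the ArCH=CH bond of an aldol condensation.
- Enabling feature: ring B is a 2-acetyl-6,6-dimethylcyclohexane-1,3,5-trione. Its C1 carbonyl sits between the quaternary C6 and the acetyl-bearing C2, so the C1–C2 bond is the Claisen bond of a 2,2-dimethyl-3,5,7-trioxo ester. That triketone is the hydrate of a 2,3,6-trisubstituted 4-pyranone whose C3 already carries the ring A benzyl group.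
- Forward order: ring A is bought as the aromatic aldehyde; the pyranone ring is built by [4+2] cycloaddition; ring A is butyrylated; the pyranone is rearranged into ring B; the ethers are cleaved; ring C, made separately by dearomatising gem-dimethylation, is joined last through a formaldehyde-derived CH2.
- Stereochemistry: the target has no stereocentre and no stereogenic double bond; the transient centres and alkene geometries on the way are erased.

Key step: step 6

Remark: ring A is the butyrylphloroglucinol ring, ring B the acetyl-bearing trione ring and ring C the propionyl-bearing trione ring. All acyl-trione rings are drawn in the enol tautomer of the target SMILES, although they exist as equilibrating enol forms.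

Remark: the four starting materials, including 1-(2,4,6-trihydroxyphenyl)propan-1-one (flopropione), are taken as purchasable.

**Route**

Step 1
Reactants: 1 methyl 2,2-dimethyl-3-oxobutanoate; 2 2,4,6-trimethoxybenzaldehyde
Product: 4 methyl (E)-2,2-dimethyl-3-oxo-5-(2,4,6-trimethoxyphenyl)pent-4-enoate, via aldol adduct 3 (not isolated)
Conditions: LiN(iPr)2 (LDA), THF, −78 °C; then 2, −78 °C; AcOH quench; crude 3, TsOH·H2O (cat.), CH2Cl2, rt
Reagents that add atoms: none
Why: Directed aldol addition of the kinetic lithium enolate of the methyl ketone (the only enolisable position of 1; the amide base at −78 °C spares the quaternary β-keto ester, which alkoxide or hydroxide would cleave by retro-Claisen reaction) to the non-enolisable aldehyde, then acid-catalysed E1 dehydration through the trimethoxybenzylic cation, which erases the carbinol centre of 3 and should give the conjugated E-alkene under thermodynamic control.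

Step 2
Reactants: 4 methyl (E)-2,2-dimethyl-3-oxo-5-(2,4,6-trimethoxyphenyl)pent-4-enoate
Product: 5 methyl 2,2-dimethyl-3-oxo-5-(2,4,6-trimethoxyphenyl)pentanoate
Conditions: H2 (1 atm), 10% Pd/C, EtOAc, rt
Reagents that add atoms: none
Why: Heterogeneous catalytic hydrogenation should saturate the conjugated styrenyl C=C far faster than it touches the hindered aliphatic ketone, the ester or the aryl ethers.

Step 3
Reactants: 5 methyl 2,2-dimethyl-3-oxo-5-(2,4,6-trimethoxyphenyl)pentanoate
Product: 6 methyl (Z)-2,2-dimethyl-3-(trimethylsilyloxy)-5-(2,4,6-trimethoxyphenyl)pent-3-enoate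
Conditions: Me3SiOTf, Et3N, CH2Cl2, 0 °C
Reagents that add atoms: trimethylsilyl trifluoromethanesulfonate, C[Si](C)(C)OS(=O)(=O)C(F)(F)F
Why: Soft enolisation and O-silylation can only go toward C4 because C2 is quaternary, and the tert-alkyl group on the carbonyl should favour the Z enol silane, whose geometry is lost later and does not matter.

Step 4
Reactants: 6 methyl (Z)-2,2-dimethyl-3-(trimethylsilyloxy)-5-(2,4,6-trimethoxyphenyl)pent-3-enoate; 7 2,2,6-trimethyl-4H-1,3-dioxin-4-one
Product: 10 methyl 2-methyl-2-[6-methyl-4-oxo-3-(2,4,6-trimethoxybenzyl)-4H-pyran-2-yl]propanoate, via acetylketene 8 (not isolated), via silyloxy dihydropyranone cycloadduct 9 (not isolated)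
Conditions: 7 (excess, slow addition), toluene, 110 °C, acetone distilled off; then TsOH·H2O (cat.), 60 °C
Reagents that add atoms: none
Why: Thermal retro-[4+2] of 7 releases acetylketene, which reacts as an oxa-diene with the electron-rich enol ether in a hetero-Diels–Alder reaction (the known acylketene/enol ether route to 4-pyranones), the nucleophilic CH carbon bonding to the ketene carbon so that the benzyl group ends at C3 and the quaternary carbon at C2; acid-promoted β-elimination of trimethylsilanol from 9 should then give the conjugated pyranone and remove both transient stereocentres.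

Step 5
Reactants: 10 methyl 2-methyl-2-[6-methyl-4-oxo-3-(2,4,6-trimethoxybenzyl)-4H-pyran-2-yl]propanoate
Product: 11 methyl 2-[3-(3-butanoyl-2,4,6-trimethoxybenzyl)-6-methyl-4-oxo-4H-pyran-2-yl]-2-methylpropanoate
Conditions: n-PrCO2H, (CF3CO)2O, CH2Cl2, 0 °C to rt
Reagents that add atoms: butanoic acid, CCCC(=O)O
Why: Friedel–Crafts acylation by the mixed butanoic trifluoroacetic anhydride at one of the two equivalent free positions of the trimethoxyarene (each ortho/para to three methoxy groups), with the protonated pyranone and the ester inert and the first acyl group blocking a second acylation; acylating at this stage keeps strong acid away from the benzyl–trione bond that exists only after ring B is made.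

Step 6
Reactants: 11 methyl 2-[3-(3-butanoyl-2,4,6-trimethoxybenzyl)-6-methyl-4-oxo-4H-pyran-2-yl]-2-methylpropanoate
Product: 13 2-acetyl-4-[(3-butanoyl-2,4,6-trimethoxyphenyl)methyl]-3,5-dihydroxy-6,6-dimethylcyclohexa-2,4-dien-1-one, via triketo ester 12 (not isolated)
Conditions: Ba(OH)2·8H2O, MeOH–H2O, 40 °C; then NaOMe in MeOH, 60 °C, same flask; 1 M HCl work-up
Reagents that add atoms: barium hydroxide, [Ba+2].[OH-].[OH-] (its hydroxide, equivalent to water, O, supplies the oxygen of the acetyl carbonyl)
Why: Proposed new method: hydroxide adds in conjugate fashion to an α-carbon of the vinylogous ester in 11 (attack at C2 or at C6 of the pyranone leads to the same chain) and retro-oxa-Michael opening releases the enolate of triketo ester 12, whose carbon between the C5 and C7 ketones then attacks the methyl ester under methoxide in a Dieckmann-type Claisen condensation, methoxide leaving and the acyl-trione being deprotonated at once. The closest known reactions are the Ba(OH)2 opening of 2,6-dimethyl-4-pyranone to heptane-2,4,6-trione and the Claisen cyclisation of 3,5,7-triketo esters to acylphloroglucinols; running both in one flask on a pyranone that carries the ester is what is new. Ring B closes in a 6-(enolexo)-exo-trig mode and no stereocentre is formed. The step needs site selectivity among the enolisable carbons, and ring size secures it: attack from the benzyl-bearing carbon would give a four-membered ring and from the terminal methyl an eight-membered ring. The quaternary carbon removes the ester α-hydrogens and with them the aldol closure to an orsellinate-type arene, slows saponification and speeds the closure by the gem-dialkyl effect, while the only remaining aldol (terminal methyl onto the neopentyl ketone) is hindered. The aryl methyl ethers prevent quinone methide cleavage of the benzylic bond, the twisted aryl ketone is inert, and the stable enolate of 13 guards it against retro-Claisen loss of the acetyl group.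

Step 7
Reactants: 13 2-acetyl-4-[(3-butanoyl-2,4,6-trimethoxyphenyl)methyl]-3,5-dihydroxy-6,6-dimethylcyclohexa-2,4-dien-1-one
Product: 14 norflavaspidic acid AB, 2-acetyl-4-[(3-butanoyl-2,4,6-trihydroxyphenyl)methyl]-3,5-dihydroxy-6,6-dimethylcyclohexa-2,4-dien-1-one
Conditions: BBr3 (excess), CH2Cl2, −78 °C to rt; then H2O, 0 °C
Reagents that add atoms: none
Why: Lewis-acid ether cleavage (bromide attack at the methyl of each boron-complexed aryl ether, helped by chelation to the butyryl carbonyl for the two ortho ethers) should free all three phenols, with ring B held as boron chelates, the butyryl group disfavouring ipso-protonation at the bridge, and low temperature holding back cyclodehydration to a xanthene.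

Step 8
Reactants: 15 1-(2,4,6-trihydroxyphenyl)propan-1-one
Product: 16 propionylfilicinic acid, 3,5-dihydroxy-6,6-dimethyl-2-propanoylcyclohexa-2,4-dien-1-one
Conditions: NaOMe, MeI (two equivalents), MeOH, 0 °C to rt; 1 M HCl work-up
Reagents that add atoms: iodomethane, CI
Why: Dearomatising double C-methylation of the acylphloroglucinol polyanion at one ring carbon is the established way to acylfilicinic acids, and limiting the iodomethane should hold back tri- and tetramethylation, the mono- and 3,5-dimethyl by-products being removed by chromatography.

Step 9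
Reactants: 14 norflavaspidic acid AB; 16 propionylfilicinic acid
Product: 17 filixic acid ABP (target), ring A bearing the butyryl group, three hydroxyls and two CH2 bridges to acetylfilicinic acid (ring B) and propionylfilicinic acid (ring C)
Conditions: 16 (excess), 37% aq. CH2O, 1% aq. KOH, 0 °C to rt, short reaction time; 1 M HCl
Reagents that add atoms: formaldehyde, C=O
Why: Hydroxymethylation, loss of hydroxide to a quinone methide (or 2-methylene trione) and Michael addition of the other enolate is the classical formaldehyde methylene-bridging of acylphloroglucinols with acylfilicinic acids; 14 and 16 each have a single free nucleophilic carbon, so only one cross product can form, and an excess of 16 should divert statistical by-products into the separable ring C homodimer.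

**Compound list**

1 | methyl 2,2-dimethyl-3-oxobutanoate | COC(=O)C(C)(C)C(C)=O | starting material
2 | 2,4,6-trimethoxybenzaldehyde | COc1cc(OC)c(C=O)c(OC)c1 | starting material
3 | methyl 5-hydroxy-2,2-dimethyl-3-oxo-5-(2,4,6-trimethoxyphenyl)pentanoate (racemic aldol adduct) | COC(=O)C(C)(C)C(=O)CC(O)c1c(OC)cc(OC)cc1OC | intermediate (not isolated)
4 | methyl (E)-2,2-dimethyl-3-oxo-5-(2,4,6-trimethoxyphenyl)pent-4-enoate | COC(=O)C(C)(C)C(=O)/C=C/c1c(OC)cc(OC)cc1OC | intermediate
5 | methyl 2,2-dimethyl-3-oxo-5-(2,4,6-trimethoxyphenyl)pentanoate | COC(=O)C(C)(C)C(=O)CCc1c(OC)cc(OC)cc1OC | intermediate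
6 | methyl (Z)-2,2-dimethyl-3-(trimethylsilyloxy)-5-(2,4,6-trimethoxyphenyl)pent-3-enoate | COC(=O)C(C)(C)/C(O[Si](C)(C)C)=C/Cc1c(OC)cc(OC)cc1OC | intermediate
7 | 2,2,6-trimethyl-4H-1,3-dioxin-4-one | CC1=CC(=O)OC(C)(C)O1 | starting material
8 | acetylketene (3-oxobut-1-en-1-one) | CC(=O)C=C=O | intermediate (not isolated)
9 | methyl 2-methyl-2-[6-methyl-4-oxo-3-(2,4,6-trimethoxybenzyl)-2-(trimethylsilyloxy)-3,4-dihydro-2H-pyran-2-yl]propanoate (racemic, mixture of diastereomers) | COC(=O)C(C)(C)C1(O[Si](C)(C)C)OC(C)=CC(=O)C1Cc2c(OC)cc(OC)cc2OC | intermediate (not isolated)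
10 | methyl 2-methyl-2-[6-methyl-4-oxo-3-(2,4,6-trimethoxybenzyl)-4H-pyran-2-yl]propanoate | COC(=O)C(C)(C)C1=C(Cc2c(OC)cc(OC)cc2OC)C(=O)C=C(C)O1 | intermediate
11 | methyl 2-[3-(3-butanoyl-2,4,6-trimethoxybenzyl)-6-methyl-4-oxo-4H-pyran-2-yl]-2-methylpropanoate | COC(=O)C(C)(C)C1=C(Cc2c(OC)cc(OC)c(C(=O)CCC)c2OC)C(=O)C=C(C)O1 | intermediate (key-step precursor)
12 | methyl 4-[(3-butanoyl-2,4,6-trimethoxyphenyl)methyl]-2,2-dimethyl-3,5,7-trioxooctanoate (racemic, present as enolates) | COC(=O)C(C)(C)C(=O)C(Cc1c(OC)cc(OC)c(C(=O)CCC)c1OC)C(=O)CC(C)=O | intermediate (not isolated)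
13 | 2-acetyl-4-[(3-butanoyl-2,4,6-trimethoxyphenyl)methyl]-3,5-dihydroxy-6,6-dimethylcyclohexa-2,4-dien-1-one | CCCC(=O)c1c(OC)cc(OC)c(CC2=C(O)C(C)(C)C(=O)C(C(C)=O)=C2O)c1OC | intermediate (key-step product)
14 | norflavaspidic acid AB, 2-acetyl-4-[(3-butanoyl-2,4,6-trihydroxyphenyl)methyl]-3,5-dihydroxy-6,6-dimethylcyclohexa-2,4-dien-1-one | CCCC(=O)c1c(O)cc(O)c(CC2=C(O)C(C)(C)C(=O)C(C(C)=O)=C2O)c1O | intermediate
15 | 1-(2,4,6-trihydroxyphenyl)propan-1-one (flopropione) | CCC(=O)c1c(O)cc(O)cc1O | starting material
16 | propionylfilicinic acid, 3,5-dihydroxy-6,6-dimethyl-2-propanoylcyclohexa-2,4-dien-1-one | CCC(=O)C1=C(O)C=C(O)C(C)(C)C1=O | intermediate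
17 | filixic acid ABP (CNP0325527.0) | CCCC(=O)c1c(O)c(CC2=C(O)C(C)(C)C(=O)C(C(C)=O)=C2O)c(O)c(CC2=C(O)C(C)(C)C(=O)C(C(=O)CC)=C2O)c1O | target

**Step count**

Total: 9 steps. Longest linear sequence: 8 steps (steps 1 to 7 and step 9); step 8 is a one-step side branch.

**Steps most likely to fail**

1. Step 6. Saponification of the ester or retro-Claisen fragmentation of the opened chain may run faster than the carbon–carbon closure, and unreacted triketone may re-close to the pyranone on acidification. The fallback uses known chemistry, sets out from 2 and comes back at 13. Aldehyde 2 is butyrylated (butyryl chloride, TiCl4, CH2Cl2) to 3-butanoyl-2,4,6-trimethoxybenzaldehyde F1. Ring B is made separately as acetylfilicinic acid F2 by NaOMe/MeI gem-dimethylation of purchased 2,4,6-trihydroxyacetophenone, as in step 8. F1 and F2 are then joined by reductive alkylation (Knoevenagel condensation and transfer hydrogenation with Hantzsch ester, L-proline as catalyst, CH2Cl2, rt), which should give 13 directly.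

2. Step 4. Dimerisation of acetylketene and loss of the silyl group may compete with capture by the hindered enol silane, and the elimination of silanol may stall. The fallback sets out from 5 and comes back at 10. (E)-3-Methoxybut-2-enoyl chloride F3 is made from the purchasable acid with oxalyl chloride. The lithium enolate of 5 (LiN(SiMe3)2, two equivalents, THF, −78 °C) is acylated at carbon with F3 to give methyl (E)-7-methoxy-2,2-dimethyl-3,5-dioxo-4-[(2,4,6-trimethoxyphenyl)methyl]oct-6-enoate F4. CF3CO2H in CH2Cl2 should then close F4 to pyranone 10 by conjugate addition of the enol oxygen and loss of methanol.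

3. Step 9. Each partner may homo-couple statistically, and base may exchange the bridge that is already present (retro-Michael release of a quinone methide and recombination with the wrong enolate), which would scramble the three rings. The fallback sets out from 14 and comes back at 17. Compound 14 is aminomethylated at its one free ring A carbon with dimethylmethylideneammonium iodide (CH2Cl2, rt) to give 2-acetyl-4-[[3-butanoyl-5-(dimethylaminomethyl)-2,4,6-trihydroxyphenyl]methyl]-3,5-dihydroxy-6,6-dimethylcyclohexa-2,4-dien-1-one F5. Heating F5 with 16 in dioxane should expel dimethylamine to give the ring A quinone methide, which is trapped by the enol carbon of 16 without free formaldehyde or aqueous alkali.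

**Further compounds**

F1 | step 6 | 3-butanoyl-2,4,6-trimethoxybenzaldehyde | CCCC(=O)c1c(OC)cc(OC)c(C=O)c1OC
F2 | step 6 | acetylfilicinic acid, 2-acetyl-3,5-dihydroxy-6,6-dimethylcyclohexa-2,4-dien-1-one | CC(=O)C1=C(O)C=C(O)C(C)(C)C1=O
F3 | step 4 | (E)-3-methoxybut-2-enoyl chloride | CO/C(C)=C/C(Cl)=O
F4 | step 4 | methyl (E)-7-methoxy-2,2-dimethyl-3,5-dioxo-4-[(2,4,6-trimethoxyphenyl)methyl]oct-6-enoate | COC(=O)C(C)(C)C(=O)C(Cc1c(OC)cc(OC)cc1OC)C(=O)/C=C(\C)OC
F5 | step 9 | 2-acetyl-4-[[3-butanoyl-5-(dimethylaminomethyl)-2,4,6-trihydroxyphenyl]methyl]-3,5-dihydroxy-6,6-dimethylcyclohexa-2,4-dien-1-one | CCCC(=O)c1c(O)c(CN(C)C)c(O)c(CC2=C(O)C(C)(C)C(=O)C(C(C)=O)=C2O)c1O
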